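Set the flasks side by side and count, for each, how many lifetimes of monomer in chains fit into the time.

    2 living end → dead end (k1 = 118 M⁻¹ s⁻¹, Ea1 = 48.0 kJ mol⁻¹)
    free monomer + initiator → living end + monomer in chains (k2 = 86.7 M⁻¹ s⁻¹, Ea2 = 50.0 kJ mol⁻¹)
    living end + transfer agent → dead chain (k3 = 2.13 M⁻¹ s⁻¹, Ea3 = 60.0 kJ mol⁻¹)
    free monomer + living end → monomer in chains + living end, rate k4*[living end]*[free monomer] (k4 = 70.5 M⁻¹ s⁻¹, Ea4 = 51.0 kJ mol⁻¹)
    free monomer + monomer in chains → side product (k5 = 3.27 M⁻¹ s⁻¹, Ea5 = 60.0 kJ mol⁻¹)
    monomer in chains → over-reaction product (k6 = 0.00748 s⁻¹, Ea6 = 94.0 kJ mol⁻¹)
    (constants at 35 °C)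

all flasks: free monomer 10 mM; transfer agent 3.00 mM; initiator 2 mol%; time 80 s
- Saturday's: temperature 55 °C
- Wednesday's: temperature 35 °C
- Friday's: temperature 15 °C
- Thursday's: temperature 75 °C

- percent here means free monomer units held: one side product counts as two
- where a step has two of a species, its rate is k times that concentration squared, and two are used at each turn
- the constants hold at 35 °C; other temperatures follow from the activation energies

- the best flask by amount of monomer in chains, in percent of the free monomer charged; "all alike" if 1.5 percentage points covers them all (Saturday's / Wednesday's / Friday's / Thursday's / all alike)
- amount of monomer in chains at the end, in percent of the free monomer charged, Saturday's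
- amount of monomer in chains at the end, in percent of the free monomer charged, Wednesday's
- amount of monomer in chains at the end, in percent of the free monomer charged, Friday's
- amount of monomer in chains at the end, in percent of the free monomer charged, Thursday's

**Question reversed.** I ask what must be true for Thursday's flask, the hottest, to hold the most monomer in chains. Chain growth speeds up 39 times from Friday's flask, the coldest, to Thursday's, and at equal c(living end) that factor must outweigh what the losses take away in between.

**Loss count.** Monomer in chains goes by two routes: free monomer attacks it, at the side-product constant times c(free monomer), and it also turns alone, at the over-reaction constant. Taken at the charged c(free monomer), their sum is a pseudo-first-order loss constant, and its inverse is a lifetime. For Friday's flask 0.562 lifetimes fit in the time, so one lifetime is 142 s; this number of lifetimes in the time is my loss count. Wednesday's flask counts 3.21, Saturday's 16.5 and Thursday's 79.1.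

**The distance.** Units made evenly through the time survive in the share one minus e to the minus count, over the count: 76.5% for Friday's flask and 1.26% for Thursday's. At equal c(living end), Thursday's flask needs its growth factor times its share to pass Friday's share, but that product is 49.1%, less than 76.5%, so on this test it falls short by a factor of 1.56. Ranking by that share, I commit to Friday's, but this ranks the flasks and gives no amounts.

**The forecast.** It names Friday's too, and it does give amounts: 13.4% for Friday's flask, where “losses are slow”, then 8.3% for Wednesday's, 0.45% for Saturday's and 0.0013% for Thursday's.

**What stands.** The simulation gives Friday's as best, with 13.8% in Friday's flask, 8.43% in Wednesday's, 0.424% in Saturday's and 0% in Thursday's. The equal c(living end) of my test does not hold at 80.0 s: Thursday's flask has 2.41 × 10⁻⁵ mM, far less than the 0.0961 mM of Friday's. In Friday's flask, at a loss count of 0.562, monomer in chains is still made 1.71 times faster than it is used up at 80.0 s, so making outruns losing there. The same flask run at 40 °C has a count of 4.88, above Wednesday's, and it holds 5.10%.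

The numbers are made up.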